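**Retrosynthetic overview**
1. The ester C–O bond is made last: catalytic enantioselective addition of MeOH to an aryl benzyl ketene sets the (R) centre, and acid methanolysis of three aryl acetates follows in the same flask.
2. Ketene ⇒ racemic 2,3-diarylpropanoic acid triacetate (acid chloride, dehydrochlorination) ⇒ (E)-2,3-diarylacrylic acid (achiral hydrogenation; the centre is erased again at the ketene stage, so no earlier stereocontrol is needed).
3. Acrylic acid ⇒ Perkin condensation of the ring A arylacetic acid with the ring B catechol aldehyde; Ac2O protects the three phenols in the same operation.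
4. Ring A acid ⇒ mono C–O coupling (hydroxylation) of the symmetric 3,5-dibromo-4-methoxyphenylacetate; ring B aldehyde ⇒ O-demethylation of 5,6-dibromovanillin.
5. No ring is formed: both benzene rings are bought with their bromine pattern in place.

Assumption: 2-(3,5-dibromo-4-hydroxyphenyl)acetic acid and 5,6-dibromovanillin are taken as catalogue compounds (each is otherwise one bromination from 4-hydroxyphenylacetic acid or 5-bromovanillin); the target is the (R)-enantiomer, as read from the SMILES.

**Step 1**
Reactants: 1 2-(3,5-dibromo-4-hydroxyphenyl)acetic acid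
Product: 2 methyl 2-(3,5-dibromo-4-methoxyphenyl)acetate
Conditions: MeI (3 equiv), K2CO3 (3 equiv), DMF, 40 °C
Reagents that add atoms: iodomethane, CI
Why: Williamson O-methylation of the phenoxide together with carboxylate alkylation (both SN2 on MeI), which works on 2,6-dibromophenoxides in DMF; no stereocentre.

**Step 2**
Reactants: 2 methyl 2-(3,5-dibromo-4-methoxyphenyl)acetate
Product: 4 2-(3-bromo-5-hydroxy-4-methoxyphenyl)acetic acid, via lithium 2-(3,5-dibromo-4-methoxyphenyl)acetate 3 (not isolated)
Conditions: Cu(acac)2 (5 mol %), N,N′-bis(4-hydroxy-2,6-dimethylphenyl)oxalamide (5 mol %), LiOH·H2O (3.1 equiv), DMSO/H2O 4:1, 80 °C, argon; then 2 M HCl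
Reagents that add atoms: lithium hydroxide, [Li+].[OH-]
Why: Copper-catalysed Ullmann-type hydroxylation of an aryl bromide after fast saponification of the ester; the two bromines are equivalent, hydroxide is limiting (one equivalent for the ester, two for one C–Br) and the first phenoxide makes the ring more electron-rich so the second coupling is slower, which favours the mono-phenol; no stereocentre.

**Step 3**
Reactants: 5 2,3-dibromo-4-hydroxy-5-methoxybenzaldehyde (5,6-dibromovanillin)
Product: 6 2,3-dibromo-4,5-dihydroxybenzaldehyde
Conditions: BBr3 (3 equiv), CH2Cl2, −78 °C to rt; then H2O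
Reagents that add atoms: none
Why: Lewis-acid aryl methyl ether cleavage, in which BBr3 complexes the ether oxygen and bromide removes the methyl group, a standard demethylation of hydroxy-methoxybenzaldehydes; no stereocentre.

**Step 4**
Reactants: 4 2-(3-bromo-5-hydroxy-4-methoxyphenyl)acetic acid; 6 2,3-dibromo-4,5-dihydroxybenzaldehyde
Product: 7 (2E)-2-(3-acetoxy-5-bromo-4-methoxyphenyl)-3-(4,5-diacetoxy-2,3-dibromophenyl)prop-2-enoic acid
Conditions: Ac2O (10 equiv), Et3N (4 equiv), 110 °C; then ice-cold 2 M HCl
Reagents that add atoms: acetic anhydride, CC(=O)OC(C)=O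
Why: Perkin condensation, in which Ac2O acetylates the three phenols and activates the acid as a mixed anhydride whose enolate adds to the aldehyde and eliminates to the (E)-acid with the two aryl groups cis, the usual outcome for arylacetic acids and ortho-substituted benzaldehydes; no stereocentre.

**Step 5**
Reactants: 7 (2E)-2-(3-acetoxy-5-bromo-4-methoxyphenyl)-3-(4,5-diacetoxy-2,3-dibromophenyl)prop-2-enoic acid
Product: 8 rac-2-(3-acetoxy-5-bromo-4-methoxyphenyl)-3-(4,5-diacetoxy-2,3-dibromophenyl)propanoic acid
Conditions: H2 (30 bar), [Rh(nbd)(dppb)]BF4 (2 mol %), Et3N (1 equiv), THF, 40 °C; then 1 M HCl wash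
Reagents that add atoms: none
Why: Carboxylate-directed homogeneous hydrogenation by a cationic rhodium diphosphine catalyst adds H2 across the trisubstituted alkene without touching aryl C–Br or aryl acetate groups; the catalyst is achiral and the centre is formed racemic on purpose, because step 6 planarises it again.

**Step 6**
Reactants: 8 rac-2-(3-acetoxy-5-bromo-4-methoxyphenyl)-3-(4,5-diacetoxy-2,3-dibromophenyl)propanoic acid
Product: 10 2-(3-acetoxy-5-bromo-4-methoxyphenyl)-3-(4,5-diacetoxy-2,3-dibromophenyl)prop-1-en-1-one (aryl benzyl ketene, used at once as a toluene solution), via acid chloride 9 (not isolated)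
Conditions: (COCl)2 (1.5 equiv), DMF (cat.), CH2Cl2, 0 °C to rt, evaporate; Me2NEt (3 equiv), toluene, rt, argon; filter, evaporate volatiles, redissolve in toluene
Reagents that add atoms: none
Why: Acid chloride formation followed by amine-mediated dehydrochlorination (E1cB through the acidic α-aryl C–H) gives a disubstituted aryl alkyl ketene, a class stable enough to handle in solution; filtration and evaporation remove the amine and its salt, which would otherwise catalyse racemic alcohol addition.

**Step 7**
Reactants: 10 2-(3-acetoxy-5-bromo-4-methoxyphenyl)-3-(4,5-diacetoxy-2,3-dibromophenyl)prop-1-en-1-one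
Product: 12 methyl (2R)-2-(3-bromo-5-hydroxy-4-methoxyphenyl)-3-(2,3-dibromo-4,5-dihydroxyphenyl)propanoate, via triacetate methyl ester 11 (not isolated)
Conditions: 3-{[3,5-bis(trifluoromethyl)phenyl]amino}-4-[(6′-methoxycinchonan-9-yl)amino]cyclobut-3-ene-1,2-dione (quinine- or quinidine-derived 9-epi squaramide, 10 mol %; the pseudo-enantiomer that delivers the (R)-ester), MeOH (1.2 equiv, slow addition), toluene/CH2Cl2 4:1, −78 °C; then 1.25 M HCl in MeOH, −78 to 40 °C
Reagents that add atoms: methanol, CO
Why: Proposed new method: catalytic enantioselective methanolysis of a ketene by a bifunctional cinchona squaramide, in which the squaramide N–H pair binds the ketene oxygen and the quinuclidine nitrogen activates MeOH as a general base, so that oxygen adds to the central ketene carbon in the plane of the substituents from the CH2 side (anti to the bulkier in-plane ring A aryl), forming the ester C–O bond and a single enolate geometry; the squaramide-bound enolate is then protonated on one face by the adjacent quinuclidinium N–H, which sets the (R) centre, and because the face is chosen by catalyst–enolate contacts and not by the size of the alcohol, MeOH itself should suffice; the closest known reaction types are tertiary-amine- and chiral-pyridine-catalysed additions of alcohols and phenols to aryl alkyl ketenes and cinchona (thio)urea or squaramide-catalysed enantioselective methanolysis of cyclic anhydrides and azlactones; the sense of induction cannot be predicted with confidence, so whether the quinine- or the pseudo-enantiomeric quinidine-derived catalyst gives (R) is fixed in a first analytical run by chiral HPLC; the final acid-catalysed transesterification removes the three aryl acetates without affecting the acid-stable stereocentre.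

**Compound list**
1 | 2-(3,5-dibromo-4-hydroxyphenyl)acetic acid | OC(=O)Cc1cc(Br)c(O)c(Br)c1 | starting material
2 | methyl 2-(3,5-dibromo-4-methoxyphenyl)acetate | COC(=O)Cc1cc(Br)c(OC)c(Br)c1 | intermediate
3 | lithium 2-(3,5-dibromo-4-methoxyphenyl)acetate | [Li+].[O-]C(=O)Cc1cc(Br)c(OC)c(Br)c1 | intermediate
4 | 2-(3-bromo-5-hydroxy-4-methoxyphenyl)acetic acid | OC(=O)Cc1cc(O)c(OC)c(Br)c1 | intermediate
5 | 2,3-dibromo-4-hydroxy-5-methoxybenzaldehyde (5,6-dibromovanillin) | O=Cc1cc(OC)c(O)c(Br)c1Br | starting material
6 | 2,3-dibromo-4,5-dihydroxybenzaldehyde | O=Cc1cc(O)c(O)c(Br)c1Br | intermediate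
7 | (2E)-2-(3-acetoxy-5-bromo-4-methoxyphenyl)-3-(4,5-diacetoxy-2,3-dibromophenyl)prop-2-enoic acid | OC(=O)/C(=C/c1cc(OC(C)=O)c(OC(C)=O)c(Br)c1Br)c1cc(OC(C)=O)c(OC)c(Br)c1 | intermediate
8 | rac-2-(3-acetoxy-5-bromo-4-methoxyphenyl)-3-(4,5-diacetoxy-2,3-dibromophenyl)propanoic acid | OC(=O)C(Cc1cc(OC(C)=O)c(OC(C)=O)c(Br)c1Br)c1cc(OC(C)=O)c(OC)c(Br)c1 | intermediate
9 | rac-2-(3-acetoxy-5-bromo-4-methoxyphenyl)-3-(4,5-diacetoxy-2,3-dibromophenyl)propanoyl chloride | ClC(=O)C(Cc1cc(OC(C)=O)c(OC(C)=O)c(Br)c1Br)c1cc(OC(C)=O)c(OC)c(Br)c1 | intermediate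
10 | 2-(3-acetoxy-5-bromo-4-methoxyphenyl)-3-(4,5-diacetoxy-2,3-dibromophenyl)prop-1-en-1-one | O=C=C(Cc1cc(OC(C)=O)c(OC(C)=O)c(Br)c1Br)c1cc(OC(C)=O)c(OC)c(Br)c1 | intermediate
11 | methyl (2R)-2-(3-acetoxy-5-bromo-4-methoxyphenyl)-3-(4,5-diacetoxy-2,3-dibromophenyl)propanoate | COC(=O)[C@H](Cc1cc(OC(C)=O)c(OC(C)=O)c(Br)c1Br)c1cc(OC(C)=O)c(OC)c(Br)c1 | intermediate
12 | methyl (2R)-2-(3-bromo-5-hydroxy-4-methoxyphenyl)-3-(2,3-dibromo-4,5-dihydroxyphenyl)propanoate | COC(=O)[C@H](Cc1cc(O)c(O)c(Br)c1Br)c1cc(O)c(OC)c(Br)c1 | target

**Step count**
Total steps: 7. Longest linear sequence: 6 (steps 1, 2, 4, 5, 6, 7; step 3 is the one-step side branch).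

**Steps most likely to fail**

Step 2 (mono-hydroxylation). The risk is a mixture of unreacted dibromide, mono-phenol and diol, or diaryl ether formation. The fallback sets out from 2 and comes back at 4, and replaces rate-based selectivity by reagent stoichiometry. Saponify 2 (LiOH, THF/H2O, rt; then HCl) to 2-(3,5-dibromo-4-methoxyphenyl)acetic acid F1. Treat it with n-BuLi (2.1 equiv, THF, −95 °C): the first equivalent forms the lithium carboxylate and the second exchanges exactly one bromine, a low-temperature halogen–lithium exchange known for bromoaryl carboxylates. Quench with B(OMe)3 and work up with acid to 2-(3-borono-5-bromo-4-methoxyphenyl)acetic acid F2, then oxidise with H2O2/NaOH (ipso-hydroxylation of the boronic acid) to reach 4.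

Step 5 (hydrogenation). The risks are sluggish reduction of the hindered trisubstituted alkene or partial loss of bromine. The fallback sets out from 7 and comes back at 8, and replaces catalytic H2 addition by a stoichiometric electron-transfer conjugate reduction: SmI2 (2.5 equiv), N,N-dimethylacetamide, t-BuOH, THF, rt, a few minutes. This is known for aryl-conjugated unsaturated acids and esters, and divalent samarium does not reduce aryl bromides on this time scale without stronger donor additives. New compounds on this path: none F0.

Step 7 (proposed new method). The risks are low enantioselectivity and a racemic background addition. The fallback uses known auxiliary chemistry, sets out from 10 and comes back at 12. Add (R)-pantolactone (1.2 equiv) with Me2NEt in toluene at −78 °C; this is the known amine-mediated diastereoselective addition of a chiral α-hydroxy lactone to aryl alkyl ketenes, which from memory gives the (R)-acyl centre with (R)-pantolactone and should be checked on the adduct before hydrolysis. The adduct is (3R)-4,4-dimethyl-2-oxooxolan-3-yl (2R)-2-(3-acetoxy-5-bromo-4-methoxyphenyl)-3-(4,5-diacetoxy-2,3-dibromophenyl)propanoate F3, whose diastereomeric purity can be raised by crystallisation or chromatography. Hydrolyse the auxiliary ester and the three acetates with AcOH/2 M HCl at 85 °C (acidic, non-racemising) to (2R)-2-(3-bromo-5-hydroxy-4-methoxyphenyl)-3-(2,3-dibromo-4,5-dihydroxyphenyl)propanoic acid F4. Fischer esterification (1.25 M HCl in MeOH, rt) then gives 12.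

**Further compounds**
F1 | step 2 | 2-(3,5-dibromo-4-methoxyphenyl)acetic acid | OC(=O)Cc1cc(Br)c(OC)c(Br)c1
F2 | step 2 | 2-(3-borono-5-bromo-4-methoxyphenyl)acetic acid | OC(=O)Cc1cc(B(O)O)c(OC)c(Br)c1
F0 | step 5 | none | none
F3 | step 7 | (3R)-4,4-dimethyl-2-oxooxolan-3-yl (2R)-2-(3-acetoxy-5-bromo-4-methoxyphenyl)-3-(4,5-diacetoxy-2,3-dibromophenyl)propanoate | CC1(C)COC(=O)[C@@H]1OC(=O)[C@H](Cc1cc(OC(C)=O)c(OC(C)=O)c(Br)c1Br)c1cc(OC(C)=O)c(OC)c(Br)c1
F4 | step 7 | (2R)-2-(3-bromo-5-hydroxy-4-methoxyphenyl)-3-(2,3-dibromo-4,5-dihydroxyphenyl)propanoic acid | OC(=O)[C@H](Cc1cc(O)c(O)c(Br)c1Br)c1cc(O)c(OC)c(Br)c1
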